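**Plan**

- Rings: upper flavan = A (benzo), C (pyran), B (catechol); lower flavan = D (benzo), F (pyran), E (catechol). Retrosynthesis cuts ring F across O1–C2 and C3–C4 (retro-[4+2]) to the ring-D salicylaldehyde 13, benzyl alcohol and the (E)-enol acetate 5. It then cuts the formyl C–C bond at C4a(D) and the interflavan C4(C)–C6(D) bond to resorcinol and the 4-benzyloxyflavan 8, and ring C across the same two bonds to aldehyde 6, benzyl alcohol and 5.
- Forward: 5 (three steps from 1); ring C (step 4); ring D attached (step 5); formyl group and benzyl ether on ring D (steps 6 and 7); ring F, the last ring (step 8); acetates off (step 9); benzyl groups off (step 10).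
- Enabling feature: in ring D the oxygen that becomes O1 sits on C8a, ortho to C4a; C4 is an oxygenated benzylic carbon and the C7 oxygen is para to C4a. The unit O–C8a=C4a–C4(OR) is therefore a latent, donor-stabilised α-alkoxy o-quinone methide. The para-oxygenated ring E makes C2 the cationic end of the C2=C3 partner, so O1–C2 and C3–C4 form with flavan regiochemistry.
- Stereochemistry: C2 and C3 of each unit come from the E geometry of 5 and a chiral Brønsted acid. C4 of ring F (and of 8) comes from the endo transition state and thermodynamic control. The 4α interflavan bond comes from anti attack on the acetoxonium ion of the 3-acetate.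
- Helpers: the benzyl group on O4 (makes the o-quinone methide), the acetyl groups on O3 (regiochemistry, participation) and the aryl benzyl ethers; all leave in steps 9 and 10.

Key step: step 8

Remark: the sense of induction of the chiral acid cannot be derived from the structure alone. It is to be read off at step 4 (one pair of enantiomers), and the enantiomer of the acid found to favour 8 is used in steps 4 and 8.

**Route**

Step 1
Reactants: 1 3,4-bis(benzyloxy)benzaldehyde; 2 bis(pinacolato)borylmethane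
Product: 3 (E)-2-[3,4-bis(benzyloxy)phenyl]ethenylboronic acid pinacol ester
Conditions: 2 (1.2 equiv), lithium 2,2,6,6-tetramethylpiperidide (1.2 equiv), THF, 0 °C; then 1, −78 °C → rt
Reagents that add atoms: none
Why: Boron–Wittig olefination, in which the α-boryl carbanion of 2 adds to the aldehyde and syn B–O elimination from the β-alkoxide gives the alkenyl boronate with E geometry (aryl and boryl groups anti in the elimination).

Step 2
Reactants: 3 (E)-alkenyl pinacol boronate
Product: 4 potassium (E)-2-[3,4-bis(benzyloxy)phenyl]ethenyltrifluoroborate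
Conditions: KHF2 (4.5 equiv), MeOH/H2O, rt
Reagents that add atoms: potassium hydrogen difluoride, [K+].[F-].F
Why: Standard exchange of a pinacol boronate for the trifluoroborate salt, which leaves the alkene geometry untouched and gives the boron partner needed for the C–O coupling.

Step 3
Reactants: 4 potassium (E)-alkenyltrifluoroborate
Product: 5 (E)-2-[3,4-bis(benzyloxy)phenyl]ethenyl acetate
Conditions: AcOH (2 equiv), Cu(OAc)2 (10 mol %), 4-(dimethylamino)pyridine (20 mol %), 4 Å molecular sieves, O2 (1 atm), MeCN, 40 °C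
Reagents that add atoms: acetic acid, CC(=O)O
Why: Chan–Lam-type oxidative C–O coupling of an alkenyltrifluoroborate with a carboxylic acid under divalent copper catalysis, a reaction type that gives enol esters with retention of the alkene geometry.

Step 4
Reactants: 6 4-(benzyloxy)-2-hydroxybenzaldehyde; 5 (E)-2-[3,4-bis(benzyloxy)phenyl]ethenyl acetate
Product: 8 (2R,3S,4R)-3-O-acetyl-4,7,3',4'-tetra-O-benzylmollisacacidin, via benzyloxy o-quinone methide 7 (not isolated)
Conditions: 5 (1.3 equiv), BnOH (3 equiv), 3,3'-bis(2,4,6-triisopropylphenyl)-1,1'-binaphthyl-2,2'-diyl N-(trifluoromethanesulfonyl)phosphoramide (5 mol %, of the handedness that gives 8), 5 Å molecular sieves, CH2Cl2, −20 °C → rt; Et3N quench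
Reagents that add atoms: benzyl alcohol, OCc1ccccc1
Why: Proposed new method: acid-catalysed condensation of 6 with BnOH and loss of water gives the (E)-α-benzyloxy o-quinone methide 7 as an ion pair with the chiral phosphoramide anion; 5 attacks it through its acetoxy-bearing carbon because the developing cation is then benzylic to the 3,4-bis(benzyloxy)phenyl ring, and the phenol oxygen closes ring C (inverse-electron-demand [4+2]); the E alkene gives 2,3-trans, the endo-aryl transition state together with reversible ionisation at C4 gives 3,4-trans, and the anion selects the alkene face (absolute configuration); the closest known reaction types are the acid-catalysed three-component hetero-Diels–Alder reaction of salicylaldehydes, alcohols or orthoformates and styrenes to 4-alkoxyflavans and the chiral-Brønsted-acid-catalysed cycloadditions of transient o-quinone methides, neither shown with a β-acyloxystyrene.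

Step 5
Reactants: 8 3-O-acetyl-4,7,3',4'-tetra-O-benzylmollisacacidin; 9 resorcinol
Product: 10 (2R,3S,4R)-3-O-acetyl-7,3',4'-tri-O-benzyl-4-(2,4-dihydroxyphenyl)flavan-3-ol
Conditions: 9 (5 equiv), BF3·OEt2 (30 mol %), CH2Cl2/THF, −20 → 0 °C
Reagents that add atoms: none
Why: Friedel–Crafts arylation of a 4-alkoxyflavan, in which BF3 ionises the C4 benzyl ether to the cation stabilised by the para 7-benzyloxy group, the 3-acetate bridges it as an acetoxonium ion and resorcinol (in excess, reacting at its C4) enters anti to the acetate to set the 4α (3,4-trans) aryl group.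

Step 6
Reactants: 10 4-(2,4-dihydroxyphenyl)flavan-3-yl acetate
Product: 12 (2R,3S,4R)-3-O-acetyl-7,3',4'-tri-O-benzyl-4-(5-formyl-2,4-dihydroxyphenyl)flavan-3-ol, via aryl iminium chloride 11 (not isolated)
Conditions: (chloromethylene)dimethyliminium chloride (1.3 equiv), MeCN, −10 °C → rt; then H2O, 40 °C
Reagents that add atoms: (chloromethylene)dimethyliminium chloride, C[N+](C)=CCl.[Cl-]; water, O
Why: Vilsmeier–Haack formylation, which on a 4-substituted resorcinol takes place para to one hydroxyl and ortho to the other (the ring-D carbon that becomes C4a) and leaves the less activated ether rings A and B alone.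

Step 7
Reactants: 12 ring-D 2,4-dihydroxybenzaldehyde
Product: 13 (2R,3S,4S)-3-O-acetyl-7,3',4'-tri-O-benzyl-4-[2-(benzyloxy)-5-formyl-4-hydroxyphenyl]flavan-3-ol
Conditions: BnBr (1.05 equiv), NaHCO3 (1.5 equiv), MeCN, 60 °C
Reagents that add atoms: benzyl bromide, BrCc1ccccc1
Why: Regioselective O-alkylation of a 2,4-dihydroxybenzaldehyde, in which the hydroxyl para to the formyl group is the more acidic and is not held in the hydrogen bond to the carbonyl, so weak base alkylates it alone and leaves free the phenol needed for the key step.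

Step 8
Reactants: 13 ring-D salicylaldehyde; 5 (E)-2-[3,4-bis(benzyloxy)phenyl]ethenyl acetate
Product: 15 bis-O-acetyl hepta-O-benzyl fisetinidol-(4α→6)-mollisacacidin, via ring-D benzyloxy o-quinone methide 14 (not isolated)
Conditions: 5 (3 equiv), BnOH (5 equiv), 3,3'-bis(2,4,6-triisopropylphenyl)-1,1'-binaphthyl-2,2'-diyl N-(trifluoromethanesulfonyl)phosphoramide (10 mol %, of the handedness that gives 15), 5 Å molecular sieves, CH2Cl2, −20 °C → rt; Et3N quench
Reagents that add atoms: benzyl alcohol, OCc1ccccc1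
Why: Proposed new method: acid-catalysed condensation of the ring-D salicylaldehyde 13 with BnOH and loss of water gives the (E)-α-benzyloxy o-quinone methide 14 (heterodiene O=C8a–C4a=C4, present as its O-protonated ion pair with the chiral phosphoramide anion, which is hydrogen-bonded to the phenolic O–H), and 5 adds to it through C3 while the charge that builds at C2 is taken up by the ring-D oxygen. The closest known reaction types are the acid-catalysed three-component hetero-Diels–Alder reaction of salicylaldehydes, alcohols or orthoformates and styrenes to 4-alkoxyflavans and the chiral-Brønsted-acid-catalysed cycloadditions of o-quinone methides formed in situ from salicylaldehydes and alcohols; the β-acyloxystyrene partner and the intermolecular catalyst control are new. Ring F closes as the six-membered adduct of an inverse-electron-demand [4+2] cycloaddition that forms C4–C3 and O1–C2, asynchronous with the C–C bond leading (in the stepwise limit a 6-exo-trig capture of the benzylic cation at C2 by the phenol). C2 and C3 become trans because the E geometry of 5 is transferred suprafacially, and their absolute configuration (2R,3S) is fixed by the chiral anion, which selects the face of C3 in the C–C bond-forming transition state; C4 (R, 2,4-cis, 3,4-trans) follows from the endo position of ring E over the (E)-heterodiene and is also the thermodynamic epimer, reachable by reversible ionisation of the benzylic ether assisted by the 3-acetate. The step needs C3 and not C2 to bond to C4, which the stronger stabilisation of a cation at C2 by the 4-alkoxyphenyl ring E than at C3 by an acyloxy group secures; it needs the cation to prefer 5 over the resorcinol-type rings A and D of a second molecule, which the excess of 5 and the return of the cation to its acetal by BnOH secure; and it needs catalyst control over the remote upper unit, which sits on C6, meta to C4a and away from both ends of the heterodiene.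

Step 9
Reactants: 15 bis-O-acetyl hepta-O-benzyl dimer
Product: 16 hepta-O-benzyl fisetinidol-(4α→6)-mollisacacidin
Conditions: K2CO3 (0.3 equiv), MeOH/THF (1:1), rt
Reagents that add atoms: none
Why: Base-catalysed methanolysis of the two secondary acetates, to which the benzylic and aryl benzyl ethers are inert and under which no stereocentre is acidic.

Step 10
Reactants: 16 hepta-O-benzyl dimer
Product: 17 fisetinidol-(4α→6)-fisetinidol-4α-ol (target)
Conditions: H2 (1 atm), Pd(OH)2/C, THF/MeOH (1:1), rt, stopped after uptake of seven equivalents of H2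
Reagents that add atoms: none
Why: Hydrogenolysis of the six aryl benzyl ethers and of the unhindered primary benzyl–oxygen bond of the C4 ether under neutral conditions, under which the ring C–O bonds at C2 and C4 of flavans should be cleaved much more slowly.

**Compound list**

All flavan units are 2,3-trans-3,4-trans. The label at the upper C4 changes between R and S only because substituent priorities on ring D change, not the geometry.

1 | 3,4-bis(benzyloxy)benzaldehyde | O=Cc1ccc(OCc2ccccc2)c(OCc2ccccc2)c1 | starting material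
2 | bis(pinacolato)borylmethane, 2,2'-methylenebis(4,4,5,5-tetramethyl-1,3,2-dioxaborolane) | CC1(C)OB(CB2OC(C)(C)C(C)(C)O2)OC1(C)C | starting material
3 | 2-[(E)-2-[3,4-bis(benzyloxy)phenyl]ethenyl]-4,4,5,5-tetramethyl-1,3,2-dioxaborolane | CC1(C)OB(/C=C/c2ccc(OCc3ccccc3)c(OCc3ccccc3)c2)OC1(C)C | intermediate
4 | potassium [(E)-2-[3,4-bis(benzyloxy)phenyl]ethenyl]trifluoroborate | [K+].F[B-](F)(F)/C=C/c1ccc(OCc2ccccc2)c(OCc2ccccc2)c1 | intermediate
5 | (E)-2-[3,4-bis(benzyloxy)phenyl]ethenyl acetate | CC(=O)O/C=C/c1ccc(OCc2ccccc2)c(OCc2ccccc2)c1 | intermediate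
6 | 4-(benzyloxy)-2-hydroxybenzaldehyde | O=Cc1ccc(OCc2ccccc2)cc1O | starting material
7 | (6E)-3-(benzyloxy)-6-[(benzyloxy)methylidene]cyclohexa-2,4-dien-1-one | c1ccccc1CO/C=C1\C=CC(OCc2ccccc2)=CC1=O | intermediate
8 | (2R,3S,4R)-4,7-bis(benzyloxy)-2-[3,4-bis(benzyloxy)phenyl]-3,4-dihydro-2H-chromen-3-yl acetate | c1ccccc1COc1ccc2c(c1)O[C@H](c1ccc(OCc3ccccc3)c(OCc3ccccc3)c1)[C@@H](OC(C)=O)[C@@H]2OCc1ccccc1 | intermediate
9 | resorcinol (benzene-1,3-diol) | Oc1cccc(O)c1 | starting material
10 | (2R,3S,4R)-7-(benzyloxy)-2-[3,4-bis(benzyloxy)phenyl]-4-(2,4-dihydroxyphenyl)-3,4-dihydro-2H-chromen-3-yl acetate | c1ccccc1COc1ccc2c(c1)O[C@H](c1ccc(OCc3ccccc3)c(OCc3ccccc3)c1)[C@@H](OC(C)=O)[C@@H]2c1ccc(O)cc1O | intermediate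
11 | N-[[5-[(2R,3S,4R)-3-acetoxy-7-(benzyloxy)-2-[3,4-bis(benzyloxy)phenyl]-3,4-dihydro-2H-chromen-4-yl]-2,4-dihydroxyphenyl]methylidene]-N-methylmethanaminium chloride | c1ccccc1COc1ccc2c(c1)O[C@H](c1ccc(OCc3ccccc3)c(OCc3ccccc3)c1)[C@@H](OC(C)=O)[C@@H]2c1cc(C=[N+](C)C)c(O)cc1O.[Cl-] | intermediate
12 | (2R,3S,4R)-7-(benzyloxy)-2-[3,4-bis(benzyloxy)phenyl]-4-(5-formyl-2,4-dihydroxyphenyl)-3,4-dihydro-2H-chromen-3-yl acetate | c1ccccc1COc1ccc2c(c1)O[C@H](c1ccc(OCc3ccccc3)c(OCc3ccccc3)c1)[C@@H](OC(C)=O)[C@@H]2c1cc(C=O)c(O)cc1O | intermediate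
13 | (2R,3S,4S)-7-(benzyloxy)-4-[2-(benzyloxy)-5-formyl-4-hydroxyphenyl]-2-[3,4-bis(benzyloxy)phenyl]-3,4-dihydro-2H-chromen-3-yl acetate | c1ccccc1COc1ccc2c(c1)O[C@H](c1ccc(OCc3ccccc3)c(OCc3ccccc3)c1)[C@@H](OC(C)=O)[C@@H]2c1cc(C=O)c(O)cc1OCc1ccccc1 | intermediate
14 | (2R,3S,4S)-7-(benzyloxy)-4-[(5E)-2-(benzyloxy)-5-[(benzyloxy)methylidene]-4-oxocyclohexa-1,6-dien-1-yl]-2-[3,4-bis(benzyloxy)phenyl]-3,4-dihydro-2H-chromen-3-yl acetate (ring D as 3-benzyloxy-6-(benzyloxymethylidene)cyclohexa-2,4-dienone carrying the flavanyl group on C4) | c1ccccc1COc1ccc2c(c1)O[C@H](c1ccc(OCc3ccccc3)c(OCc3ccccc3)c1)[C@@H](OC(C)=O)[C@@H]2C1=C/C(=C\OCc3ccccc3)C(=O)C=C1OCc1ccccc1 | intermediate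
15 | (2R,3S,4R)-6-[(2R,3S,4S)-3-acetoxy-7-(benzyloxy)-2-[3,4-bis(benzyloxy)phenyl]-3,4-dihydro-2H-chromen-4-yl]-4,7-bis(benzyloxy)-2-[3,4-bis(benzyloxy)phenyl]-3,4-dihydro-2H-chromen-3-yl acetate | c1ccccc1COc1ccc2c(c1)O[C@H](c1ccc(OCc3ccccc3)c(OCc3ccccc3)c1)[C@@H](OC(C)=O)[C@@H]2c1cc2c(cc1OCc1ccccc1)O[C@H](c1ccc(OCc3ccccc3)c(OCc3ccccc3)c1)[C@@H](OC(C)=O)[C@@H]2OCc1ccccc1 | intermediate
16 | (2R,3S,4R)-4,7-bis(benzyloxy)-6-[(2R,3S,4S)-7-(benzyloxy)-2-[3,4-bis(benzyloxy)phenyl]-3-hydroxy-3,4-dihydro-2H-chromen-4-yl]-2-[3,4-bis(benzyloxy)phenyl]-3,4-dihydro-2H-chromen-3-ol | c1ccccc1COc1ccc2c(c1)O[C@H](c1ccc(OCc3ccccc3)c(OCc3ccccc3)c1)[C@@H](O)[C@@H]2c1cc2c(cc1OCc1ccccc1)O[C@H](c1ccc(OCc3ccccc3)c(OCc3ccccc3)c1)[C@@H](O)[C@@H]2OCc1ccccc1 | intermediate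
17 | (2R,3S,4R)-2-(3,4-dihydroxyphenyl)-6-[(2R,3S,4R)-2-(3,4-dihydroxyphenyl)-3,7-dihydroxy-3,4-dihydro-2H-chromen-4-yl]-3,4-dihydro-2H-chromene-3,4,7-triol | Oc1ccc2c(c1)O[C@H](c1ccc(O)c(O)c1)[C@@H](O)[C@@H]2c1cc2c(cc1O)O[C@H](c1ccc(O)c(O)c1)[C@@H](O)[C@@H]2O | target

**Step count and risks**

Total steps: 10. Longest linear sequence: 10 steps (1 → 3 → 4 → 5 → 8 → 10 → 12 → 13 → 15 → 16 → 17).

Steps most likely to fail:

1. Step 8 (Proposed new method). What may go wrong:
   - bonding of the alkene through C2 instead of C3;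
   - acid-catalysed addition of benzyl alcohol to the enol acetate or acyl transfer from it;
   - Friedel–Crafts capture of the benzylic cation by the electron-rich rings of a second molecule;
   - insufficient facial control by the chiral anion.

   Fallback (known chemistry), setting out from 13 and coming back at 17: the ring-D phenol of 13 is protected as the methoxymethyl ether F1 (MOMCl, iPr2NEt, CH2Cl2). Methylmagnesium bromide (excess, THF, 0 °C) adds to the aldehyde and cleaves the acetate to give the benzylic alcohol F2 (both carbinol epimers, of no consequence), which MnO2 (CH2Cl2) oxidises to the 2'-(methoxymethoxy)acetophenone F3. Claisen–Schmidt condensation with aldehyde 1 (KOH, EtOH/THF) gives the (E)-chalcone F4, and Juliá–Colonna epoxidation (poly-L-leucine, urea–hydrogen peroxide, DBU, THF) gives the (αR,βS)-epoxide F5. HCl in MeOH/THF removes the MOM group, and the freed phenol opens the epoxide at the benzylic carbon with inversion to give the 2,3-trans-dihydroflavonol F6. Hydrogenolysis (H2, Pd(OH)2/C, THF/MeOH) gives the free phenolic ketone F7, and NaBH4 (EtOH, 0 °C) reduces the C4 carbonyl to the 3,4-trans alcohol 17.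

2. Step 4 (Proposed new method). What may go wrong: the same processes as in step 8, plus incomplete enantioselectivity that would carry through as diastereomers later.

   Fallback (known chemistry), setting out from 1 and coming back at 10: commercial 1-[4-(benzyloxy)-2-hydroxyphenyl]ethanone is protected as its methoxymethyl ether F8 (MOMCl, NaH, DMF) and condensed with 1 (KOH, EtOH) to the (E)-chalcone F9. Juliá–Colonna epoxidation as above gives the (αR,βS)-epoxide F10, and HCl/MeOH cyclises it to the (2R,3R)-dihydroflavonol F11. NaBH4 (EtOH, 0 °C) gives the 2,3-trans-3,4-trans diol F12, and Ac2O/pyridine/4-(dimethylamino)pyridine gives the diacetate F13. Arylation with resorcinol 9 under BF3·OEt2 as in step 5, the 4-acetate now being the leaving group, gives 10.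

3. Step 10. What may go wrong: hydrogenolysis of the ring-F benzylic C4–O bond, either in place of the benzyl–oxygen bond or after it, with loss of the 4-hydroxyl.

   Fallback, setting out from 16 and coming back at 17: the C4 benzyl ether of 16 is exchanged for hydroxyl by acid-catalysed solvolysis (pyridinium p-toluenesulfonate, THF/H2O, 40 °C) to give the hexa-O-benzyl triol F14. The benzylic C4 alcohol alone is oxidised with MnO2 to the ketone F6 (listed under the fallback to step 8). Hydrogenolysis to F7 followed by NaBH4 reduction then gives 17, so that no benzylic C4–O single bond meets hydrogen and the catalyst.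

Further compounds
F1 | step 8 | (2R,3S,4S)-7-(benzyloxy)-4-[2-(benzyloxy)-5-formyl-4-(methoxymethoxy)phenyl]-2-[3,4-bis(benzyloxy)phenyl]-3,4-dihydro-2H-chromen-3-yl acetate | c1ccccc1COc1ccc2c(c1)O[C@H](c1ccc(OCc3ccccc3)c(OCc3ccccc3)c1)[C@@H](OC(C)=O)[C@@H]2c1cc(C=O)c(OCOC)cc1OCc1ccccc1
F2 | step 8 | 1-[4-(benzyloxy)-5-[(2R,3S,4S)-7-(benzyloxy)-2-[3,4-bis(benzyloxy)phenyl]-3-hydroxy-3,4-dihydro-2H-chromen-4-yl]-2-(methoxymethoxy)phenyl]ethanol (carbinol epimers) | c1ccccc1COc1ccc2c(c1)O[C@H](c1ccc(OCc3ccccc3)c(OCc3ccccc3)c1)[C@@H](O)[C@@H]2c1cc(C(C)O)c(OCOC)cc1OCc1ccccc1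
F3 | step 8 | 1-[4-(benzyloxy)-5-[(2R,3S,4S)-7-(benzyloxy)-2-[3,4-bis(benzyloxy)phenyl]-3-hydroxy-3,4-dihydro-2H-chromen-4-yl]-2-(methoxymethoxy)phenyl]ethanone | c1ccccc1COc1ccc2c(c1)O[C@H](c1ccc(OCc3ccccc3)c(OCc3ccccc3)c1)[C@@H](O)[C@@H]2c1cc(C(C)=O)c(OCOC)cc1OCc1ccccc1
F4 | step 8 | (E)-1-[4-(benzyloxy)-5-[(2R,3S,4S)-7-(benzyloxy)-2-[3,4-bis(benzyloxy)phenyl]-3-hydroxy-3,4-dihydro-2H-chromen-4-yl]-2-(methoxymethoxy)phenyl]-3-[3,4-bis(benzyloxy)phenyl]prop-2-en-1-one | c1ccccc1COc1ccc2c(c1)O[C@H](c1ccc(OCc3ccccc3)c(OCc3ccccc3)c1)[C@@H](O)[C@@H]2c1cc(C(=O)/C=C/c3ccc(OCc4ccccc4)c(OCc4ccccc4)c3)c(OCOC)cc1OCc1ccccc1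
F5 | step 8 | [4-(benzyloxy)-5-[(2R,3S,4S)-7-(benzyloxy)-2-[3,4-bis(benzyloxy)phenyl]-3-hydroxy-3,4-dihydro-2H-chromen-4-yl]-2-(methoxymethoxy)phenyl][(2R,3S)-3-[3,4-bis(benzyloxy)phenyl]oxiran-2-yl]methanone | c1ccccc1COc1ccc2c(c1)O[C@H](c1ccc(OCc3ccccc3)c(OCc3ccccc3)c1)[C@@H](O)[C@@H]2c1cc(C(=O)[C@@H]3O[C@H]3c3ccc(OCc4ccccc4)c(OCc4ccccc4)c3)c(OCOC)cc1OCc1ccccc1
F6 | step 8 | (2R,3R)-7-(benzyloxy)-6-[(2R,3S,4S)-7-(benzyloxy)-2-[3,4-bis(benzyloxy)phenyl]-3-hydroxy-3,4-dihydro-2H-chromen-4-yl]-2-[3,4-bis(benzyloxy)phenyl]-3-hydroxy-2,3-dihydro-4H-chromen-4-one | c1ccccc1COc1ccc2c(c1)O[C@H](c1ccc(OCc3ccccc3)c(OCc3ccccc3)c1)[C@@H](O)[C@@H]2c1cc2c(cc1OCc1ccccc1)O[C@H](c1ccc(OCc3ccccc3)c(OCc3ccccc3)c1)[C@@H](O)C2=O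
F7 | step 8 | (2R,3R)-2-(3,4-dihydroxyphenyl)-6-[(2R,3S,4R)-2-(3,4-dihydroxyphenyl)-3,7-dihydroxy-3,4-dihydro-2H-chromen-4-yl]-3,7-dihydroxy-2,3-dihydro-4H-chromen-4-one | Oc1ccc2c(c1)O[C@H](c1ccc(O)c(O)c1)[C@@H](O)[C@@H]2c1cc2c(cc1O)O[C@H](c1ccc(O)c(O)c1)[C@@H](O)C2=O
F8 | step 4 | 1-[4-(benzyloxy)-2-(methoxymethoxy)phenyl]ethanone | CC(=O)c1ccc(OCc2ccccc2)cc1OCOC
F9 | step 4 | (E)-1-[4-(benzyloxy)-2-(methoxymethoxy)phenyl]-3-[3,4-bis(benzyloxy)phenyl]prop-2-en-1-one | COCOc1cc(OCc2ccccc2)ccc1C(=O)/C=C/c1ccc(OCc2ccccc2)c(OCc2ccccc2)c1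
F10 | step 4 | [4-(benzyloxy)-2-(methoxymethoxy)phenyl][(2R,3S)-3-[3,4-bis(benzyloxy)phenyl]oxiran-2-yl]methanone | COCOc1cc(OCc2ccccc2)ccc1C(=O)[C@@H]1O[C@H]1c1ccc(OCc2ccccc2)c(OCc2ccccc2)c1
F11 | step 4 | (2R,3R)-7-(benzyloxy)-2-[3,4-bis(benzyloxy)phenyl]-3-hydroxy-2,3-dihydro-4H-chromen-4-one | c1ccccc1COc1ccc2c(c1)O[C@H](c1ccc(OCc3ccccc3)c(OCc3ccccc3)c1)[C@@H](O)C2=O
F12 | step 4 | (2R,3S,4R)-7-(benzyloxy)-2-[3,4-bis(benzyloxy)phenyl]-3,4-dihydro-2H-chromene-3,4-diol | c1ccccc1COc1ccc2c(c1)O[C@H](c1ccc(OCc3ccccc3)c(OCc3ccccc3)c1)[C@@H](O)[C@@H]2O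
F13 | step 4 | (2R,3R,4R)-7-(benzyloxy)-2-[3,4-bis(benzyloxy)phenyl]-3,4-dihydro-2H-chromene-3,4-diyl diacetate (2,3-trans-3,4-trans) | c1ccccc1COc1ccc2c(c1)O[C@H](c1ccc(OCc3ccccc3)c(OCc3ccccc3)c1)[C@@H](OC(C)=O)[C@@H]2OC(C)=O
F14 | step 10 | (2R,3S,4R)-7-(benzyloxy)-6-[(2R,3S,4S)-7-(benzyloxy)-2-[3,4-bis(benzyloxy)phenyl]-3-hydroxy-3,4-dihydro-2H-chromen-4-yl]-2-[3,4-bis(benzyloxy)phenyl]-3,4-dihydro-2H-chromene-3,4-diol | c1ccccc1COc1ccc2c(c1)O[C@H](c1ccc(OCc3ccccc3)c(OCc3ccccc3)c1)[C@@H](O)[C@@H]2c1cc2c(cc1OCc1ccccc1)O[C@H](c1ccc(OCc3ccccc3)c(OCc3ccccc3)c1)[C@@H](O)[C@@H]2O
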